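**Plan**

- Labels: dihydrobenzofuran O1, C2, C3, C3a, C4–C7, C7a; ring A = guaiacyl on C2; side chain C1' (carbinol, on C5), C2' (bears guaiacyl ring C), C3' (CH2OH).
- Retrosynthesis: remove two benzyl and two TBS groups, trace C1'–OH back to C1'–B, then cut C2'–C(ring C) together with C1'–C5. This gives a ring C aryl triflate, an (E)-3-silyloxypropenyl boronate and a 5-bromo-dihydrobenzofuran; the ring O1–C2–C3–C3a–C7a is cut at C2–C3 to an aryl diazoacetate.
- Enabling feature: C1'(OH)–C2'(ring C)–C3'H2OH carries the benzofuran ring (through C5) and ring C on neighbouring sp3 carbons with oxygen on C1'. This is the anti 1,2-diarylation pattern of an E alkenyl–boron unit in which boron stands in for the C1' hydroxyl and is removed by oxidation.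
- Forward: the furan ring is closed first by rhodium-carbene insertion into the benzylic ether C–H, with the C5–Br handle (para to O1) carried from 4-bromoguaiacol; the side chain is then joined in one three-component operation, oxidised and deprotected.
- Stereochemistry: C2 from the chiral dirhodium carboxylate, C3 by epimerization to trans; C1' and C2' from the chiral palladium catalyst (absolute) and from E geometry, anti 1,2-shift, retentive reductive elimination and retentive C–B oxidation (relative).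

Key step: step 11

Abbreviations: PTTL = N-phthaloyl-tert-leucinate; L = (αS,αS)-2,2'-bis(α-dimethylaminobenzyl)-(R,R)-1,1'-bis(diphenylphosphino)ferrocene (the Rp,Rp enantiomer of MandyPhos); mac = the diolate of diol 14.

Assumption (chemistry): the facial preferences of Rh2(R-PTTL)4 in step 4 and of the palladium–L catalyst in step 11 are taken by analogy with simpler substrates; should either prove opposite, the mirror-image catalyst or ligand is used and nothing else changes.

**Route**

Step 1
Reactants: 1 4-bromo-2-methoxyphenol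
Product: 2 4-bromo-2-iodo-6-methoxyphenol
Conditions: I2 (1.05 equiv), NaHCO3 (1.5 equiv), MeOH/H2O, 0 °C to rt
Reagents that add atoms: iodine, II
Why: Electrophilic aromatic iodination of the phenoxide; the position para to oxygen is blocked by bromine, so iodine should enter the free position ortho to the hydroxyl.

Step 2
Reactants: 2 4-bromo-2-iodo-6-methoxyphenol; 3 4-(benzyloxy)-3-methoxybenzyl alcohol
Product: 4 1-(benzyloxy)-4-[(4-bromo-2-iodo-6-methoxyphenoxy)methyl]-2-methoxybenzene
Conditions: PPh3, DIAD, THF, 0 °C to rt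
Reagents that add atoms: none
Why: Mitsunobu etherification of an acidic phenol with a primary, electron-rich benzylic alcohol, which avoids handling the unstable benzylic halide.

Step 3
Reactants: 4 1-(benzyloxy)-4-[(4-bromo-2-iodo-6-methoxyphenoxy)methyl]-2-methoxybenzene; 5 ethyl diazoacetate
Product: 6 ethyl 2-(2-{[4-(benzyloxy)-3-methoxyphenyl]methoxy}-5-bromo-3-methoxyphenyl)-2-diazoacetate
Conditions: Pd(PPh3)4 (5 mol %), Ag2CO3 (0.5 equiv), Et3N (1.3 equiv), toluene, rt, dark
Reagents that add atoms: none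
Why: Palladium-catalysed cross-coupling of an aryl iodide with the acidic C–H of a diazoacetate with retention of the diazo group; zerovalent palladium should insert into C–I far faster than into C–Br at room temperature.

Step 4
Reactants: 6 ethyl 2-(2-{[4-(benzyloxy)-3-methoxyphenyl]methoxy}-5-bromo-3-methoxyphenyl)-2-diazoacetate
Product: 7 ethyl (2S,3R)-2-[4-(benzyloxy)-3-methoxyphenyl]-5-bromo-7-methoxy-2,3-dihydro-1-benzofuran-3-carboxylate (2,3-cis)
Conditions: Rh2(R-PTTL)4 (1 mol %), toluene, −60 °C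
Reagents that add atoms: none
Why: Intramolecular 1,5 C–H insertion of the donor/acceptor rhodium carbene into the electron-rich benzylic ether C–H closes the five-membered ring (C2–C3 bond); the concerted insertion should give the cis ester, and the chiral carboxylate ligands select the enantiotopic hydrogen and so set C2.

Step 5
Reactants: 7 cis ester
Product: 8 ethyl (2S,3S)-2-[4-(benzyloxy)-3-methoxyphenyl]-5-bromo-7-methoxy-2,3-dihydro-1-benzofuran-3-carboxylate (2,3-trans)
Conditions: NaOEt (0.3 equiv), EtOH/THF, 0 °C to rt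
Reagents that add atoms: none
Why: Base-mediated epimerization through the ester enolate at C3 to the thermodynamically preferred trans isomer; C2 is not enolisable and should keep its configuration.

Step 6
Reactants: 8 trans ester
Product: 9 [(2S,3R)-2-[4-(benzyloxy)-3-methoxyphenyl]-5-bromo-7-methoxy-2,3-dihydro-1-benzofuran-3-yl]methanol
Conditions: LiBH4, THF/MeOH, 0 °C to rt
Reagents that add atoms: none
Why: Borohydride reduction of the ester to the primary alcohol, leaving the aryl bromide and benzyl ethers intact; no stereocentre is touched (the change of the C3 descriptor is formal).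

Step 7
Reactants: 9 primary alcohol
Product: 10 {[(2S,3R)-2-[4-(benzyloxy)-3-methoxyphenyl]-5-bromo-7-methoxy-2,3-dihydro-1-benzofuran-3-yl]methoxy}(tert-butyl)dimethylsilane
Conditions: TBSCl, imidazole, DMF, rt
Reagents that add atoms: tert-butyldimethylsilyl chloride, CC(C)(C)[Si](C)(C)Cl
Why: Standard silylation of a primary alcohol, needed so that no acidic proton is present during the lithiation of step 11.

Step 8
Reactants: 11 4-(benzyloxy)-3-methoxyphenol
Product: 12 4-(benzyloxy)-3-methoxyphenyl trifluoromethanesulfonate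
Conditions: Tf2O, pyridine, CH2Cl2, 0 °C
Reagents that add atoms: trifluoromethanesulfonic anhydride, O=S(=O)(OS(=O)(=O)C(F)(F)F)C(F)(F)F
Why: O-sulfonylation of the phenol turns ring C into a halide-free electrophile whose ipso carbon lies para to the protected hydroxyl and meta to the methoxy group.

Step 9
Reactants: 13 acenaphthylene-1,2-dione (acenaphthoquinone)
Product: 14 (1R,2S)-1,2-dimethyl-1,2-dihydroacenaphthylene-1,2-diol (cis, meso)
Conditions: AlMe3 (3 equiv), toluene, 0 °C to rt; aqueous work-up; recrystallisation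
Reagents that add atoms: trimethylaluminium, C[Al](C)C
Why: Double 1,2-addition of methyl to the vicinal diketone; the second methyl should add on the face of the first methyl, away from the aluminium alkoxide, to give the cis diol needed for a cyclic boronate.

Step 10
Reactants: 15 tert-butyldimethyl(prop-2-yn-1-yloxy)silane; 14 cis diol
Product: 17 cyclic boronic ester of (E)-3-[(tert-butyldimethylsilyl)oxy]prop-1-en-1-ylboronic acid with diol 14 (alkenyl–B(mac)), via catechol alkenylboronate 16 (not isolated)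
Conditions: catecholborane (1.1 equiv), neat, 70 °C; then 14, THF, rt
Reagents that add atoms: catecholborane, B1Oc2ccccc2O1
Why: Syn hydroboration of the terminal alkyne places boron on the terminal carbon and fixes the E geometry, and the catechol ester then exchanges with the chelating ditertiary cis diol (hydroboration followed by transesterification).

Step 11
Reactants: 10 aryl bromide; 17 alkenyl–B(mac); 12 aryl triflate
Product: 20 B(mac) ester of (1S,2R)-1-[(2S,3R)-2-[4-(benzyloxy)-3-methoxyphenyl]-3-{[(tert-butyldimethylsilyl)oxy]methyl}-7-methoxy-2,3-dihydro-1-benzofuran-5-yl]-2-[4-(benzyloxy)-3-methoxyphenyl]-3-[(tert-butyldimethylsilyl)oxy]propylboronic acid, via aryllithium 18 (not isolated), via lithium boron ate complex 19 (not isolated)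
Conditions: 10, t-BuLi (2.0 equiv), Et2O, −78 °C; then 17, −78 °C to rt; solvent exchange to THF, KOTf (2 equiv); then 12 (1.1 equiv), Pd(OAc)2 (3 mol %), L (3.6 mol %), 60 °C
Reagents that add atoms: none
Why: Bromine–lithium exchange gives aryllithium 18, which adds to the boron of 17 to form the four-coordinate ate complex 19, and KOTf removes the bromide that would otherwise block the catalyst. Oxidative addition of triflate 12 to zerovalent palladium gives a cationic aryl complex of divalent palladium that binds the alkene of 19 and triggers a 1,2-metallate shift: the benzofuranyl group moves from boron to the boron-bearing carbon anti to palladium, and reductive elimination with retention then forms the bond between ring C and the CH2OTBS-bearing carbon. The closest known reaction type is the palladium-catalysed enantioselective conjunctive cross-coupling of beta-substituted alkenyl boron ate complexes carrying the mac diol with aryl triflates; no ring is closed. Of the two new stereocentres, the boron-bearing carbon (S) is set by the alkene face that the palladium–L complex selects, and the neighbouring carbon (R) follows from the E geometry of 17 together with anti migration and retentive reductive elimination, which places boron (later hydroxyl) and ring C syn along the chain. The step needs the metallate shift to outrun direct transmetallation of the alkenyl or aryl group (secured by the hindered mac diolate on boron), reductive elimination to outrun beta-hydride and beta-silyloxy elimination of the alkylpalladium (secured by the chelating bisphosphine and the aryl partner), and catalyst control to override the distant C2 and C3 centres (secured by their remoteness from the alkene).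

Step 12
Reactants: 20 secondary boronic ester
Product: 21 (1S,2R)-1-[(2S,3R)-2-[4-(benzyloxy)-3-methoxyphenyl]-3-{[(tert-butyldimethylsilyl)oxy]methyl}-7-methoxy-2,3-dihydro-1-benzofuran-5-yl]-2-[4-(benzyloxy)-3-methoxyphenyl]-3-[(tert-butyldimethylsilyl)oxy]propan-1-ol
Conditions: 30% aq H2O2, 3 M aq NaOH, THF, 0 °C to rt
Reagents that add atoms: hydrogen peroxide, OO
Why: Oxidation of the boronic ester by 1,2-migration of carbon from boron to oxygen with retention, which converts the temporary C–B bond into the C1' hydroxyl without touching either new stereocentre.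

Step 13
Reactants: 21 bis-silyl ether
Product: 22 (1S,2R)-1-[(2S,3R)-2-[4-(benzyloxy)-3-methoxyphenyl]-3-(hydroxymethyl)-7-methoxy-2,3-dihydro-1-benzofuran-5-yl]-2-[4-(benzyloxy)-3-methoxyphenyl]propane-1,3-diol
Conditions: TBAF (3 equiv), THF, 0 °C to rt
Reagents that add atoms: none
Why: Fluoride-mediated cleavage of both primary TBS ethers, done while the phenols are still benzylated so that no phenoxide can open the benzylic aryl ether of the furan ring.

Step 14
Reactants: 22 bis-benzyl ether
Product: 23 (1S,2R)-1-[(2S,3R)-2-(4-hydroxy-3-methoxyphenyl)-3-(hydroxymethyl)-7-methoxy-2,3-dihydro-1-benzofuran-5-yl]-2-(4-hydroxy-3-methoxyphenyl)propane-1,3-diol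
Conditions: H2 (1 atm), 10% Pd/C, EtOAc/EtOH, rt, stopped at full conversion
Reagents that add atoms: none
Why: Catalytic hydrogenolysis of the two aryl benzyl ethers under neutral conditions, which should be much faster than cleavage of the benzylic C2–O1 and C1'–OH bonds.

**Compound list**

1 | 4-bromo-2-methoxyphenol | COc1cc(Br)ccc1O | starting material
2 | 4-bromo-2-iodo-6-methoxyphenol | COc1cc(Br)cc(I)c1O | intermediate
3 | 4-(benzyloxy)-3-methoxybenzyl alcohol | COc1cc(CO)ccc1OCc1ccccc1 | starting material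
4 | 1-(benzyloxy)-4-[(4-bromo-2-iodo-6-methoxyphenoxy)methyl]-2-methoxybenzene | COc1cc(COc2c(I)cc(Br)cc2OC)ccc1OCc1ccccc1 | intermediate
5 | ethyl diazoacetate | CCOC(=O)C=[N+]=[N-] | starting material
6 | ethyl 2-(2-{[4-(benzyloxy)-3-methoxyphenyl]methoxy}-5-bromo-3-methoxyphenyl)-2-diazoacetate | CCOC(=O)C(=[N+]=[N-])c1cc(Br)cc(OC)c1OCc1ccc(OCc2ccccc2)c(OC)c1 | intermediate
7 | ethyl (2S,3R)-2-[4-(benzyloxy)-3-methoxyphenyl]-5-bromo-7-methoxy-2,3-dihydro-1-benzofuran-3-carboxylate (cis) | COc1cc([C@H]2Oc3c(OC)cc(Br)cc3[C@H]2C(=O)OCC)ccc1OCc1ccccc1 | intermediate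
8 | ethyl (2S,3S)-2-[4-(benzyloxy)-3-methoxyphenyl]-5-bromo-7-methoxy-2,3-dihydro-1-benzofuran-3-carboxylate (trans) | COc1cc([C@H]2Oc3c(OC)cc(Br)cc3[C@@H]2C(=O)OCC)ccc1OCc1ccccc1 | intermediate
9 | [(2S,3R)-2-[4-(benzyloxy)-3-methoxyphenyl]-5-bromo-7-methoxy-2,3-dihydro-1-benzofuran-3-yl]methanol | COc1cc([C@H]2Oc3c(OC)cc(Br)cc3[C@@H]2CO)ccc1OCc1ccccc1 | intermediate
10 | {[(2S,3R)-2-[4-(benzyloxy)-3-methoxyphenyl]-5-bromo-7-methoxy-2,3-dihydro-1-benzofuran-3-yl]methoxy}(tert-butyl)dimethylsilane | COc1cc([C@H]2Oc3c(OC)cc(Br)cc3[C@@H]2CO[Si](C)(C)C(C)(C)C)ccc1OCc1ccccc1 | intermediate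
11 | 4-(benzyloxy)-3-methoxyphenol | COc1cc(O)ccc1OCc1ccccc1 | starting material
12 | 4-(benzyloxy)-3-methoxyphenyl trifluoromethanesulfonate | COc1cc(OS(=O)(=O)C(F)(F)F)ccc1OCc1ccccc1 | intermediate
13 | acenaphthylene-1,2-dione | O=C1C(=O)c2cccc3cccc1c23 | starting material
14 | (1R,2S)-1,2-dimethyl-1,2-dihydroacenaphthylene-1,2-diol (cis, meso) | C[C@@]1(O)[C@](C)(O)c2cccc3cccc1c23 | intermediate
15 | tert-butyldimethyl(prop-2-yn-1-yloxy)silane | C#CCO[Si](C)(C)C(C)(C)C | starting material
16 | 2-[(E)-3-{[tert-butyl(dimethyl)silyl]oxy}prop-1-en-1-yl]-1,3,2-benzodioxaborole | CC(C)(C)[Si](C)(C)OC/C=C/B1Oc2ccccc2O1 | intermediate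
17 | cyclic boronic ester of (E)-3-[(tert-butyldimethylsilyl)oxy]prop-1-en-1-ylboronic acid with diol 14 | CC(C)(C)[Si](C)(C)OC/C=C/B1O[C@@]2(C)c3cccc4cccc(c34)[C@@]2(C)O1 | intermediate
18 | [(2S,3R)-2-[4-(benzyloxy)-3-methoxyphenyl]-3-{[(tert-butyldimethylsilyl)oxy]methyl}-7-methoxy-2,3-dihydro-1-benzofuran-5-yl]lithium | COc1cc([C@H]2Oc3c(OC)cc([Li])cc3[C@@H]2CO[Si](C)(C)C(C)(C)C)ccc1OCc1ccccc1 | intermediate
19 | lithium salt of the four-coordinate borate formed from 18 and 17 (boron bears the benzofuran-5-yl group, the E alkenyl group and the mac diolate) | [Li+].COc1cc([C@H]2Oc3c(OC)cc([B-]4(/C=C/CO[Si](C)(C)C(C)(C)C)O[C@@]5(C)c6cccc7cccc(c67)[C@@]5(C)O4)cc3[C@@H]2CO[Si](C)(C)C(C)(C)C)ccc1OCc1ccccc1 | intermediate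
20 | B(mac) ester of (1S,2R)-1-[(2S,3R)-2-[4-(benzyloxy)-3-methoxyphenyl]-3-{[(tert-butyldimethylsilyl)oxy]methyl}-7-methoxy-2,3-dihydro-1-benzofuran-5-yl]-2-[4-(benzyloxy)-3-methoxyphenyl]-3-[(tert-butyldimethylsilyl)oxy]propylboronic acid | COc1cc([C@H]2Oc3c(OC)cc([C@@H](B4O[C@@]5(C)c6cccc7cccc(c67)[C@@]5(C)O4)[C@@H](CO[Si](C)(C)C(C)(C)C)c4ccc(OCc5ccccc5)c(OC)c4)cc3[C@@H]2CO[Si](C)(C)C(C)(C)C)ccc1OCc1ccccc1 | intermediate
21 | (1S,2R)-1-[(2S,3R)-2-[4-(benzyloxy)-3-methoxyphenyl]-3-{[(tert-butyldimethylsilyl)oxy]methyl}-7-methoxy-2,3-dihydro-1-benzofuran-5-yl]-2-[4-(benzyloxy)-3-methoxyphenyl]-3-[(tert-butyldimethylsilyl)oxy]propan-1-ol | COc1cc([C@H]2Oc3c(OC)cc([C@@H](O)[C@@H](CO[Si](C)(C)C(C)(C)C)c4ccc(OCc5ccccc5)c(OC)c4)cc3[C@@H]2CO[Si](C)(C)C(C)(C)C)ccc1OCc1ccccc1 | intermediate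
22 | (1S,2R)-1-[(2S,3R)-2-[4-(benzyloxy)-3-methoxyphenyl]-3-(hydroxymethyl)-7-methoxy-2,3-dihydro-1-benzofuran-5-yl]-2-[4-(benzyloxy)-3-methoxyphenyl]propane-1,3-diol | COc1cc([C@H]2Oc3c(OC)cc([C@@H](O)[C@@H](CO)c4ccc(OCc5ccccc5)c(OC)c4)cc3[C@@H]2CO)ccc1OCc1ccccc1 | intermediate
23 | (1S,2R)-1-[(2S,3R)-2-(4-hydroxy-3-methoxyphenyl)-3-(hydroxymethyl)-7-methoxy-2,3-dihydro-1-benzofuran-5-yl]-2-(4-hydroxy-3-methoxyphenyl)propane-1,3-diol | COc1cc([C@H]2Oc3c(OC)cc([C@@H](O)[C@@H](CO)c4ccc(O)c(OC)c4)cc3[C@@H]2CO)ccc1O | target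

**Step count and risks**

Total steps: 14. Longest linear sequence: 11 (steps 1 to 7, then 11 to 14).

Steps most likely to fail:

1. Step 11. The alkylpalladium intermediate may lose hydride or silyloxide before reductive elimination, direct transmetallation may give the biaryl or the alkenyl arene, or facial control may be eroded by the chiral aryl group. The fallback sets out from 10 and comes back at 22. Bromine–lithium exchange of 10 (t-BuLi, THF, −78 °C) and quenching with DMF would give (2S,3R)-2-[4-(benzyloxy)-3-methoxyphenyl]-3-{[(tert-butyldimethylsilyl)oxy]methyl}-7-methoxy-2,3-dihydro-1-benzofuran-5-carbaldehyde F1. The imide (4S)-4-benzyl-3-{[4-(benzyloxy)-3-methoxyphenyl]acetyl}-1,3-oxazolidin-2-one F2 would be made from commercial [4-(benzyloxy)-3-methoxyphenyl]acetic acid (PivCl, Et3N, then the lithium salt of (S)-4-benzyloxazolidin-2-one). Its Z boron enolate (Bu2BOTf, iPr2NEt, CH2Cl2, −78 °C) would add to F1 in an Evans syn aldol reaction to give the aldol adduct (4S)-4-benzyl-3-[(2S,3S)-2-aryl-3-hydroxy-3-(benzofuran-5-yl)propanoyl]-1,3-oxazolidin-2-one F3; the chair transition state and the auxiliary set both centres, and 2S,3S in the imide corresponds to 1S,2R in the diol. Reductive removal of the auxiliary (LiBH4, THF/MeOH, 0 °C) would give the mono-silylated 1,3-diol F4, and TBAF would then deliver 22.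

2. Step 3. Oxidative addition and coupling at the C–I bond flanked by the bulky benzyloxy group may be slow, so that insertion into C–Br or palladium-induced loss of nitrogen from the product competes. The fallback sets out from 4 and comes back at 6. Iodine–magnesium exchange (iPrMgCl·LiCl, THF, −40 °C, where the C–Br bond should not exchange) and addition to excess diethyl oxalate at −78 °C would give ethyl 2-(2-{[4-(benzyloxy)-3-methoxyphenyl]methoxy}-5-bromo-3-methoxyphenyl)-2-oxoacetate F5. Condensation with TsNHNH2 (EtOH, 50 °C) would give the tosylhydrazone F6, and DBU in CH2Cl2 at rt (Bamford–Stevens elimination of sulfinate) would give 6.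

3. Step 4. Discrimination between the two enantiotopic benzylic hydrogens may be insufficient, because the C7 methoxy group next to the ether oxygen twists the benzyloxy arm. The fallback sets out from 6 and comes back at 9, replacing asymmetric catalysis by resolution. Rh2(OAc)4 (CH2Cl2, rt) would give the racemic cis ester F7, NaOEt/EtOH the racemic trans ester F8, and LiBH4 the racemic trans alcohol F9. Acylation with (1S)-camphanic chloride (pyridine, DMAP, CH2Cl2) would give two diastereomeric camphanates to be separated by crystallisation or chromatography: the camphanate of the (2S,3R) alcohol F10 and the camphanate of the (2R,3S) alcohol F11 (discarded). The configuration of F10 would be secured by crystallography, and K2CO3 in MeOH would release 9.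

**Further compounds**

F1 | step 11 | (2S,3R)-2-[4-(benzyloxy)-3-methoxyphenyl]-3-{[(tert-butyldimethylsilyl)oxy]methyl}-7-methoxy-2,3-dihydro-1-benzofuran-5-carbaldehyde | COc1cc([C@H]2Oc3c(OC)cc(C=O)cc3[C@@H]2CO[Si](C)(C)C(C)(C)C)ccc1OCc1ccccc1
F2 | step 11 | (4S)-4-benzyl-3-{[4-(benzyloxy)-3-methoxyphenyl]acetyl}-1,3-oxazolidin-2-one | O=C(Cc1ccc(OCc2ccccc2)c(OC)c1)N1[C@@H](Cc2ccccc2)COC1=O
F3 | step 11 | (4S)-4-benzyl-3-[(2S,3S)-2-[4-(benzyloxy)-3-methoxyphenyl]-3-[(2S,3R)-2-[4-(benzyloxy)-3-methoxyphenyl]-3-{[(tert-butyldimethylsilyl)oxy]methyl}-7-methoxy-2,3-dihydro-1-benzofuran-5-yl]-3-hydroxypropanoyl]-1,3-oxazolidin-2-one | COc1cc([C@H]2Oc3c(OC)cc([C@@H](O)[C@@H](C(=O)N4[C@@H](Cc5ccccc5)COC4=O)c4ccc(OCc5ccccc5)c(OC)c4)cc3[C@@H]2CO[Si](C)(C)C(C)(C)C)ccc1OCc1ccccc1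
F4 | step 11 | (1S,2R)-1-[(2S,3R)-2-[4-(benzyloxy)-3-methoxyphenyl]-3-{[(tert-butyldimethylsilyl)oxy]methyl}-7-methoxy-2,3-dihydro-1-benzofuran-5-yl]-2-[4-(benzyloxy)-3-methoxyphenyl]propane-1,3-diol | COc1cc([C@H]2Oc3c(OC)cc([C@@H](O)[C@@H](CO)c4ccc(OCc5ccccc5)c(OC)c4)cc3[C@@H]2CO[Si](C)(C)C(C)(C)C)ccc1OCc1ccccc1
F5 | step 3 | ethyl 2-(2-{[4-(benzyloxy)-3-methoxyphenyl]methoxy}-5-bromo-3-methoxyphenyl)-2-oxoacetate | CCOC(=O)C(=O)c1cc(Br)cc(OC)c1OCc1ccc(OCc2ccccc2)c(OC)c1
F6 | step 3 | ethyl 2-(2-{[4-(benzyloxy)-3-methoxyphenyl]methoxy}-5-bromo-3-methoxyphenyl)-2-[2-(4-methylbenzenesulfonyl)hydrazinylidene]acetate (E/Z mixture) | CCOC(=O)C(=NNS(=O)(=O)c1ccc(C)cc1)c1cc(Br)cc(OC)c1OCc1ccc(OCc2ccccc2)c(OC)c1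
F7 | step 4 | racemic cis ethyl 2-[4-(benzyloxy)-3-methoxyphenyl]-5-bromo-7-methoxy-2,3-dihydro-1-benzofuran-3-carboxylate (both enantiomers) | COc1cc([C@H]2Oc3c(OC)cc(Br)cc3[C@H]2C(=O)OCC)ccc1OCc1ccccc1.COc1cc([C@@H]2Oc3c(OC)cc(Br)cc3[C@@H]2C(=O)OCC)ccc1OCc1ccccc1
F8 | step 4 | racemic trans ethyl 2-[4-(benzyloxy)-3-methoxyphenyl]-5-bromo-7-methoxy-2,3-dihydro-1-benzofuran-3-carboxylate (both enantiomers) | COc1cc([C@H]2Oc3c(OC)cc(Br)cc3[C@@H]2C(=O)OCC)ccc1OCc1ccccc1.COc1cc([C@@H]2Oc3c(OC)cc(Br)cc3[C@H]2C(=O)OCC)ccc1OCc1ccccc1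
F9 | step 4 | racemic trans [2-[4-(benzyloxy)-3-methoxyphenyl]-5-bromo-7-methoxy-2,3-dihydro-1-benzofuran-3-yl]methanol (both enantiomers) | COc1cc([C@H]2Oc3c(OC)cc(Br)cc3[C@@H]2CO)ccc1OCc1ccccc1.COc1cc([C@@H]2Oc3c(OC)cc(Br)cc3[C@H]2CO)ccc1OCc1ccccc1
F10 | step 4 | [(2S,3R)-2-[4-(benzyloxy)-3-methoxyphenyl]-5-bromo-7-methoxy-2,3-dihydro-1-benzofuran-3-yl]methyl (1S,4R)-4,7,7-trimethyl-3-oxo-2-oxabicyclo[2.2.1]heptane-1-carboxylate | COc1cc([C@H]2Oc3c(OC)cc(Br)cc3[C@@H]2COC(=O)[C@@]23CC[C@@](C)(C(=O)O2)C3(C)C)ccc1OCc1ccccc1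
F11 | step 4 | [(2R,3S)-2-[4-(benzyloxy)-3-methoxyphenyl]-5-bromo-7-methoxy-2,3-dihydro-1-benzofuran-3-yl]methyl (1S,4R)-4,7,7-trimethyl-3-oxo-2-oxabicyclo[2.2.1]heptane-1-carboxylate | COc1cc([C@@H]2Oc3c(OC)cc(Br)cc3[C@H]2COC(=O)[C@@]23CC[C@@](C)(C(=O)O2)C3(C)C)ccc1OCc1ccccc1
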